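**Retrosynthetic overview**
1. Target 26 comes from bis-silyl ether 25 by desilylation. 25 comes from allylic bromide 18 and alkyne 23 by hydrozirconation and palladium-catalysed alkenyl–allyl coupling, which forms the CH2–CH= bond of the skipped diene. The S carbinol of 23 derives from the Sharpless epoxide 19 of geraniol.
2. 18 comes from chromene ester 14 by partial reduction, E-selective Wittig olefination, reduction and bromination.
3. The strategy rests on the pyran ring (O1, C2, C3, C4, C4a, C8a): its C3=C4 double bond ties benzylic C4 to C3, the neighbour of the fully substituted stereocentre C2. Cutting C3=C4 back to C4=O and C3=CH2 gives 12, the salicylaldehyde ether of a tertiary vinyl carbinol. In the forward sense this is a photochemical carbonyl–olefin metathesis through oxetane 13 with loss of formaldehyde.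
4. 12 comes from salicylaldehyde 4 (from 2-methylhydroquinone 1) and allylic carbonate 11 (from geraniol 5) by palladium-catalysed asymmetric O-allylation, which sets C2.
5. Ring order: the benzene ring is bought with 1; the pyran ring is the only ring made (step 9); the oxetane is transient.

Key step: step 9

The enantiomer of the diamide diphosphine in step 8 is chosen to give (S)-12 from the E-carbonate; this sense of induction must be confirmed on the first batch, and both enantiomers of the ligand are equally available.

**Route**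

Step 1
Reactants: 1 2-methylhydroquinone
Product: 2 4-(tert-butyldimethylsilyloxy)-2-methylphenol
Conditions: TBSCl (1.0 equiv), imidazole, DMF, 0 °C
Reagents that add atoms: tert-butyldimethylsilyl chloride, CC(C)(C)[Si](C)(C)Cl
Why: Sterically controlled monosilylation should take the hydroxyl at C4, which has no ortho substituent, in preference to the hydroxyl flanked by the methyl group; the bis-silyl ether and the minor regioisomer are removed by chromatography.

Step 2
Reactants: 2 4-(tert-butyldimethylsilyloxy)-2-methylphenol
Product: 4 5-(tert-butyldimethylsilyloxy)-2-hydroxy-3-methylbenzaldehyde, via salicyl alcohol 3 (not isolated)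
Conditions: MgCl2, Et3N, (CH2O)n, MeCN, reflux; cold dilute HCl work-up
Reagents that add atoms: formaldehyde (as paraformaldehyde), C=O
Why: In this magnesium-mediated ortho-formylation (Casnati–Skattebøl reaction) the magnesium phenoxide directs hydroxymethylation to the only free ortho position, and the salicyl alkoxide 3 is oxidised in the flask by Oppenauer-type hydride transfer to a second formaldehyde, conditions the aryl silyl ether should tolerate.

Step 3
Reactants: 5 geraniol
Product: 6 (2E)-3,7-dimethylocta-2,6-dien-1-yl methyl carbonate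
Conditions: ClCO2Me, pyridine, CH2Cl2, 0 °C
Reagents that add atoms: methyl chloroformate, COC(Cl)=O
Why: O-Acylation of the primary allylic alcohol installs the carbonate that later serves as the leaving group and internal base source for palladium.

Step 4
Reactants: 6 (2E)-3,7-dimethylocta-2,6-dien-1-yl methyl carbonate
Product: 7 (2E)-5-(3,3-dimethyloxiran-2-yl)-3-methylpent-2-en-1-yl methyl carbonate
Conditions: mCPBA (1.05 equiv), NaHCO3, CH2Cl2, 0 °C
Reagents that add atoms: 3-chloroperoxybenzoic acid, OOC(=O)c1cccc(Cl)c1
Why: Prilezhaev epoxidation with one equivalent of peracid should select the electron-rich 6,7-alkene, because the 2,3-alkene is deactivated by the allylic carbonate; the epoxide is racemic and its stereocentre is destroyed in step 5.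

Step 5
Reactants: 7 (2E)-5-(3,3-dimethyloxiran-2-yl)-3-methylpent-2-en-1-yl methyl carbonate
Product: 9 (2E)-3-methyl-6-oxohex-2-en-1-yl methyl carbonate, via vicinal diol 8 (not isolated)
Conditions: H5IO6, THF/H2O, 0 °C → rt
Reagents that add atoms: none
Why: Acid-promoted hydration of the epoxide (water enters at the tertiary carbon, so its oxygen leaves with acetone) followed by periodate glycol cleavage (Malaprade reaction) shortens the chain to the aldehyde without touching the allylic carbonate or the E-alkene.

Step 6
Reactants: 9 (2E)-3-methyl-6-oxohex-2-en-1-yl methyl carbonate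
Product: 10 (4E)-6-[(methoxycarbonyl)oxy]-4-methylhex-4-enoic acid
Conditions: NaClO2, NaH2PO4, 2-methylbut-2-ene, t-BuOH/H2O, rt
Reagents that add atoms: sodium chlorite, [Na+].[O-]Cl=O
Why: Pinnick oxidation converts the aldehyde into the acid under buffered conditions, with 2-methylbut-2-ene scavenging hypochlorous acid so that the trisubstituted alkene and the carbonate stay intact.

Step 7
Reactants: 10 (4E)-6-[(methoxycarbonyl)oxy]-4-methylhex-4-enoic acid
Product: 11 methyl (4E)-6-[(methoxycarbonyl)oxy]-4-methylhex-4-enoate
Conditions: MeI, K2CO3, DMF, rt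
Reagents that add atoms: iodomethane, CI
Why: SN2 O-methylation of the potassium carboxylate gives the methyl ester in the absence of any nucleophile that could attack the allylic carbonate.

Step 8
Reactants: 4 5-(tert-butyldimethylsilyloxy)-2-hydroxy-3-methylbenzaldehyde; 11 methyl (4E)-6-[(methoxycarbonyl)oxy]-4-methylhex-4-enoate
Product: 12 methyl (4S)-4-[4-(tert-butyldimethylsilyloxy)-2-formyl-6-methylphenoxy]-4-methylhex-5-enoate
Conditions: Pd2(dba)3·CHCl3 (2.5 mol %), trans-N,N′-(cyclohexane-1,2-diyl)bis[2-(diphenylphosphanyl)benzamide] (7.5 mol %; ligand enantiomer chosen for the S configuration of 12), degassed CH2Cl2, rt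
Reagents that add atoms: none
Why: In this asymmetric Tsuji–Trost allylic etherification, zerovalent palladium ionises the E-carbonate to a syn-configured 1,1-disubstituted allyl complex, the methoxide set free deprotonates the phenol, and the phenoxide attacks the more substituted allyl terminus inside the chiral pocket of the ligand, which sets C2 as S by catalyst control.

Step 9
Reactants: 12 methyl (4S)-4-[4-(tert-butyldimethylsilyloxy)-2-formyl-6-methylphenoxy]-4-methylhex-5-enoate
Product: 14 methyl 3-[(2S)-6-(tert-butyldimethylsilyloxy)-2,8-dimethyl-2H-chromen-2-yl]propanoate, via chroman-fused oxetane 13 (not isolated)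
Conditions: hν (365 nm, Pyrex), degassed C6H6 (0.005 M), 20 °C; lamp off; then CH2Cl2, BF3·OEt2 (0.3 equiv), −20 → 0 °C; Et3N quench
Reagents that add atoms: none
Why: Excitation of the aryl aldehyde and intersystem crossing give the n,π* triplet, whose oxygen attacks the terminal CH2 of the vinyl group to give the 1,4-biradical with its radical centres at benzylic C4 and secondary C3, and spin inversion with C3–C4 bonding completes an intramolecular Paternò–Büchi cycloaddition to oxetane 13. BF3 then ionises the strained benzylic C4–O bond (the cation is stabilised by the ortho ether oxygen O1) and the C3–CH2 bond breaks in a Grob-type retro-[2+2] step that expels formaldehyde and leaves the C3=C4 alkene, so that the two operations amount to a stepwise carbonyl–olefin metathesis, whose closest known relatives are the photocycloaddition and acid-cycloreversion metatheses of aryl carbonyl compounds bearing tethered alkenes and the catalytic ring-closing carbonyl–olefin metathesis of O-allyl salicylaldehydes to 2H-chromenes. The pyran ring (O1, C2, C3, C4, C4a, C8a) is closed by the C4–C3 bond in a 6-exo mode with respect to the vinyl group, the carbonyl oxygen being parked on the exocyclic CH2 until it leaves with it. The two stereocentres created at C3 and C4 of 13 are necessarily cis at the ring fusion and otherwise uncontrolled, which is immaterial because both become sp2 in the cycloreversion, while C2 has no bond made or broken and no stereocentre of 14 originates here. The step needs regioselectivity (oxygen to the terminal carbon, not the crossed, bridged adduct) and chemoselectivity against hydrogen abstraction: the former follows from the more substituted biradical and from the four-atom link C4a–C8a–O1–C2 that makes the six-membered closure the natural one, the latter from a substrate that has no hydrogen on C2, no allylic hydrogen on the vinyl group, no alkyl group ortho to the formyl group and no second alkene. The acid is added only after the lamp is switched off, because the 2H-chromene is photochromic and its electrocyclic opening to an ortho-quinone methide would racemise C2.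

Step 10
Reactants: 14 methyl 3-[(2S)-6-(tert-butyldimethylsilyloxy)-2,8-dimethyl-2H-chromen-2-yl]propanoate
Product: 15 3-[(2S)-6-(tert-butyldimethylsilyloxy)-2,8-dimethyl-2H-chromen-2-yl]propanal
Conditions: i-Bu2AlH (1.05 equiv), CH2Cl2, −78 °C; MeOH, then aq. KNaC4H4O6
Reagents that add atoms: none
Why: Partial reduction of the aliphatic methyl ester at −78 °C stops at the aluminium hemiacetal, which releases the aldehyde on work-up; the chromene, the aryl silyl ether and C2 are unaffected.

Step 11
Reactants: 15 3-[(2S)-6-(tert-butyldimethylsilyloxy)-2,8-dimethyl-2H-chromen-2-yl]propanal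
Product: 16 ethyl (2E)-5-[(2S)-6-(tert-butyldimethylsilyloxy)-2,8-dimethyl-2H-chromen-2-yl]-2-methylpent-2-enoate
Conditions: Ph3P=C(CH3)CO2Et, CH2Cl2, rt → 40 °C
Reagents that add atoms: ethyl 2-(triphenylphosphoranylidene)propanoate, CCOC(=O)C(C)=P(c1ccccc1)(c1ccccc1)c1ccccc1
Why: Wittig olefination with the stabilised α-methyl ylide should give the trisubstituted enoate with E geometry, as is usual for reversible oxaphosphetane formation from unhindered aliphatic aldehydes.

Step 12
Reactants: 16 ethyl (2E)-5-[(2S)-6-(tert-butyldimethylsilyloxy)-2,8-dimethyl-2H-chromen-2-yl]-2-methylpent-2-enoate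
Product: 17 (2E)-5-[(2S)-6-(tert-butyldimethylsilyloxy)-2,8-dimethyl-2H-chromen-2-yl]-2-methylpent-2-en-1-ol
Conditions: i-Bu2AlH (2.5 equiv), CH2Cl2, −78 → 0 °C; aq. KNaC4H4O6
Reagents that add atoms: none
Why: 1,2-Reduction of the conjugated ester with excess aluminium hydride gives the allylic alcohol with the E geometry retained.

Step 13
Reactants: 17 (2E)-5-[(2S)-6-(tert-butyldimethylsilyloxy)-2,8-dimethyl-2H-chromen-2-yl]-2-methylpent-2-en-1-ol
Product: 18 tert-butyl{[(2S)-2-[(3E)-5-bromo-4-methylpent-3-en-1-yl]-2,8-dimethyl-2H-chromen-6-yl]oxy}dimethylsilane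
Conditions: CBr4, PPh3, CH2Cl2, 0 °C; used without delay
Reagents that add atoms: tetrabromomethane, BrC(Br)(Br)Br
Why: Appel bromination replaces the primary allylic hydroxyl by SN2 displacement of the alkoxyphosphonium ion under neutral conditions, preserving the E-alkene, the chromene and the silyl ether.

Step 14
Reactants: 5 geraniol
Product: 19 [(2S,3S)-3-methyl-3-(4-methylpent-3-en-1-yl)oxiran-2-yl]methanol
Conditions: Ti(O-i-Pr)4 (5 mol %), L-(+)-diethyl tartrate (7.5 mol %), t-BuOOH, 4 Å molecular sieves, CH2Cl2, −20 °C
Reagents that add atoms: tert-butyl hydroperoxide, CC(C)(C)OO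
Why: In the Sharpless asymmetric epoxidation the titanium tartrate complex delivers oxygen to one face of the allylic alcohol only, setting the 2S,3S epoxide by reagent control, while the isolated 6,7-alkene does not react.

Step 15
Reactants: 19 [(2S,3S)-3-methyl-3-(4-methylpent-3-en-1-yl)oxiran-2-yl]methanol
Product: 20 (2R,3S)-2-(chloromethyl)-3-methyl-3-(4-methylpent-3-en-1-yl)oxirane
Conditions: PPh3, CCl4, NaHCO3, reflux
Reagents that add atoms: tetrachloromethane, ClC(Cl)(Cl)Cl
Why: Appel chlorination exchanges the primary hydroxyl for chloride with the epoxide intact (the descriptor at C2 changes only because of the priority of chlorine).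

Step 16
Reactants: 20 (2R,3S)-2-(chloromethyl)-3-methyl-3-(4-methylpent-3-en-1-yl)oxirane
Product: 22 (3S)-3,7-dimethyloct-6-en-1-yn-3-ol, via chlorovinyl carbinol 21 (not isolated)
Conditions: n-BuLi (3.3 equiv), THF, −78 → −30 °C; aq. NH4Cl
Reagents that add atoms: none
Why: In this base-induced double elimination of a 2,3-epoxy chloride, deprotonation at the chloromethyl carbon opens the epoxide to the chlorovinyl alkoxide 21 and dehydrochlorination gives the acetylide; the C3–O bond is never broken, so the S tertiary carbinol is inherited from the epoxide.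

Step 17
Reactants: 22 (3S)-3,7-dimethyloct-6-en-1-yn-3-ol
Product: 23 {[(3S)-3,7-dimethyloct-6-en-1-yn-3-yl]oxy}triethylsilane
Conditions: Et3SiOTf, 2,6-lutidine, CH2Cl2, −78 → 0 °C
Reagents that add atoms: triethylsilyl trifluoromethanesulfonate, CC[Si](CC)(CC)OS(=O)(=O)C(F)(F)F
Why: Silylation of the hindered tertiary alcohol with the silyl triflate masks the hydroxyl so that it cannot consume zirconium hydride in step 18.

Step 18
Reactants: 23 {[(3S)-3,7-dimethyloct-6-en-1-yn-3-yl]oxy}triethylsilane; 18 tert-butyl{[(2S)-2-[(3E)-5-bromo-4-methylpent-3-en-1-yl]-2,8-dimethyl-2H-chromen-6-yl]oxy}dimethylsilane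
Product: 25 tert-butyldimethyl{[(2S)-2,8-dimethyl-2-[(3E,6E,8S)-4,8,12-trimethyl-8-(triethylsilyloxy)trideca-3,6,11-trien-1-yl]-2H-chromen-6-yl]oxy}silane, via alkenylzirconocene 24 (not isolated)
Conditions: 23 (1.3 equiv), Cp2Zr(H)Cl (1.2 equiv), THF, rt; then 18 (1.0 equiv), Pd(PPh3)4 (5 mol %), THF, 0 °C → rt
Reagents that add atoms: none
Why: Hydrozirconation of the terminal alkyne (syn addition, zirconium on the terminal carbon) gives the E-alkenylzirconocene 24, which undergoes palladium-catalysed Negishi-type alkenyl–allyl cross-coupling at the primary terminus of the allylic bromide with retention of both alkene geometries, forming the skipped 1,4-diene.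

Step 19
Reactants: 25 tert-butyldimethyl{[(2S)-2,8-dimethyl-2-[(3E,6E,8S)-4,8,12-trimethyl-8-(triethylsilyloxy)trideca-3,6,11-trien-1-yl]-2H-chromen-6-yl]oxy}silane
Product: 26 (2S)-2-[(3E,6E,8S)-8-hydroxy-4,8,12-trimethyltrideca-3,6,11-trien-1-yl]-2,8-dimethyl-2H-chromen-6-ol
Conditions: Bu4NF (3 equiv), THF, 0 °C → rt; aq. NH4Cl work-up, under argon
Reagents that add atoms: none
Why: Fluoride-mediated desilylation removes the aryl tert-butyldimethylsilyl ether and the tertiary triethylsilyl ether together, under conditions that affect neither the chromene, the skipped diene nor either stereocentre.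

**Compound list**
1 | 2-methylbenzene-1,4-diol (2-methylhydroquinone) | Cc1cc(O)ccc1O | starting material
2 | 4-(tert-butyldimethylsilyloxy)-2-methylphenol | Cc1cc(O[Si](C)(C)C(C)(C)C)ccc1O | intermediate
3 | 4-(tert-butyldimethylsilyloxy)-2-(hydroxymethyl)-6-methylphenol (present as its magnesium salt; not isolated) | Cc1cc(O[Si](C)(C)C(C)(C)C)cc(CO)c1O | intermediate
4 | 5-(tert-butyldimethylsilyloxy)-2-hydroxy-3-methylbenzaldehyde | Cc1cc(O[Si](C)(C)C(C)(C)C)cc(C=O)c1O | intermediate
5 | geraniol, (2E)-3,7-dimethylocta-2,6-dien-1-ol | CC(C)=CCC/C(C)=C/CO | starting material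
6 | (2E)-3,7-dimethylocta-2,6-dien-1-yl methyl carbonate | CC(C)=CCC/C(C)=C/COC(=O)OC | intermediate
7 | (2E)-5-(3,3-dimethyloxiran-2-yl)-3-methylpent-2-en-1-yl methyl carbonate (racemic) | CC1(C)OC1CC/C(C)=C/COC(=O)OC | intermediate
8 | (2E)-6,7-dihydroxy-3,7-dimethyloct-2-en-1-yl methyl carbonate (racemic; not isolated) | CC(C)(O)C(O)CC/C(C)=C/COC(=O)OC | intermediate
9 | (2E)-3-methyl-6-oxohex-2-en-1-yl methyl carbonate | O=CCC/C(C)=C/COC(=O)OC | intermediate
10 | (4E)-6-[(methoxycarbonyl)oxy]-4-methylhex-4-enoic acid | OC(=O)CC/C(C)=C/COC(=O)OC | intermediate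
11 | methyl (4E)-6-[(methoxycarbonyl)oxy]-4-methylhex-4-enoate | COC(=O)CC/C(C)=C/COC(=O)OC | intermediate
12 | methyl (4S)-4-[4-(tert-butyldimethylsilyloxy)-2-formyl-6-methylphenoxy]-4-methylhex-5-enoate | COC(=O)CC[C@@](Oc1c(C)cc(O[Si](C)(C)C(C)(C)C)cc1C=O)(C)C=C | intermediate
13 | methyl 3-[(2S)-6-(tert-butyldimethylsilyloxy)-2,8-dimethyl-4,3-(epoxymethano)chroman-2-yl]propanoate (oxetane cis-fused across C3–C4, oxygen on C4 and CH2 on C3; both cis-fused diastereomers; not isolated) | COC(=O)CC[C@]1(C)Oc2c(C)cc(O[Si](C)(C)C(C)(C)C)cc2C2OCC12 | intermediate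
14 | methyl 3-[(2S)-6-(tert-butyldimethylsilyloxy)-2,8-dimethyl-2H-chromen-2-yl]propanoate | COC(=O)CC[C@@]1(C)C=Cc2cc(O[Si](C)(C)C(C)(C)C)cc(C)c2O1 | intermediate
15 | 3-[(2S)-6-(tert-butyldimethylsilyloxy)-2,8-dimethyl-2H-chromen-2-yl]propanal | O=CCC[C@@]1(C)C=Cc2cc(O[Si](C)(C)C(C)(C)C)cc(C)c2O1 | intermediate
16 | ethyl (2E)-5-[(2S)-6-(tert-butyldimethylsilyloxy)-2,8-dimethyl-2H-chromen-2-yl]-2-methylpent-2-enoate | CCOC(=O)/C(C)=C/CC[C@@]1(C)C=Cc2cc(O[Si](C)(C)C(C)(C)C)cc(C)c2O1 | intermediate
17 | (2E)-5-[(2S)-6-(tert-butyldimethylsilyloxy)-2,8-dimethyl-2H-chromen-2-yl]-2-methylpent-2-en-1-ol | OC/C(C)=C/CC[C@@]1(C)C=Cc2cc(O[Si](C)(C)C(C)(C)C)cc(C)c2O1 | intermediate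
18 | tert-butyl{[(2S)-2-[(3E)-5-bromo-4-methylpent-3-en-1-yl]-2,8-dimethyl-2H-chromen-6-yl]oxy}dimethylsilane | BrC/C(C)=C/CC[C@@]1(C)C=Cc2cc(O[Si](C)(C)C(C)(C)C)cc(C)c2O1 | intermediate
19 | [(2S,3S)-3-methyl-3-(4-methylpent-3-en-1-yl)oxiran-2-yl]methanol | CC(C)=CCC[C@]1(C)O[C@H]1CO | intermediate
20 | (2R,3S)-2-(chloromethyl)-3-methyl-3-(4-methylpent-3-en-1-yl)oxirane | CC(C)=CCC[C@]1(C)O[C@H]1CCl | intermediate
21 | (3S)-1-chloro-3,7-dimethylocta-1,6-dien-3-ol (present as its lithium alkoxide, alkene geometry not defined; not isolated) | CC(C)=CCC[C@](C)(O)C=CCl | intermediate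
22 | (3S)-3,7-dimethyloct-6-en-1-yn-3-ol | CC(C)=CCC[C@](C)(O)C#C | intermediate
23 | {[(3S)-3,7-dimethyloct-6-en-1-yn-3-yl]oxy}triethylsilane | CC(C)=CCC[C@](C)(O[Si](CC)(CC)CC)C#C | intermediate
24 | chlorobis(cyclopentadienyl)[(1E,3S)-3,7-dimethyl-3-(triethylsilyloxy)octa-1,6-dien-1-yl]zirconium (rings drawn σ-bonded in the string; not isolated) | CC(C)=CCC[C@](C)(O[Si](CC)(CC)CC)/C=C/[Zr](Cl)(C1C=CC=C1)C1C=CC=C1 | intermediate
25 | tert-butyldimethyl{[(2S)-2,8-dimethyl-2-[(3E,6E,8S)-4,8,12-trimethyl-8-(triethylsilyloxy)trideca-3,6,11-trien-1-yl]-2H-chromen-6-yl]oxy}silane | CC(C)=CCC[C@](C)(O[Si](CC)(CC)CC)/C=C/C/C(C)=C/CC[C@@]1(C)C=Cc2cc(O[Si](C)(C)C(C)(C)C)cc(C)c2O1 | intermediate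
26 | (2S)-2-[(3E,6E,8S)-8-hydroxy-4,8,12-trimethyltrideca-3,6,11-trien-1-yl]-2,8-dimethyl-2H-chromen-6-ol | CC(C)=CCC[C@](C)(O)/C=C/C/C(C)=C/CC[C@@]1(C)C=Cc2cc(O)cc(C)c2O1 | target

**Step count**
Total: 19 steps. Longest linear sequence: 13 steps (geraniol 5 through steps 3–13, then 18 and 19).

**Steps most likely to fail**

Step 9 (key step).
- What may go wrong: the photocycloaddition may be inefficient, because the lowest triplet of the doubly oxygenated benzaldehyde may have largely π,π* character, or because hydrogen abstraction from the chain through an eight-membered transition state competes. The Lewis-acid opening of 13 may also drift towards proton loss from C3, or towards Prins-type recapture of formaldehyde by the electron-rich product, instead of fragmentation.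
- Fallback: the C3=C4 bond is made by olefin metathesis instead. Aldehyde 12 is methylenated (Ph3PCH3Br, KN(SiMe3)2, THF, −78 → 0 °C; the non-stabilised ylide takes the aldehyde and leaves the ester) to the styrene methyl (4S)-4-[4-(tert-butyldimethylsilyloxy)-2-ethenyl-6-methylphenoxy]-4-methylhex-5-enoate F1. Ring-closing metathesis of F1 with the second-generation Grubbs catalyst (CH2Cl2, 40 °C, loss of ethene) returns to the route at 14, with C2 untouched.

Step 8.
- What may go wrong: the phenoxide of 4 carries two ortho substituents and is a good leaving group. Attack at the primary allyl terminus, re-ionisation of the product ether by zerovalent palladium, and incomplete facial discrimination could each erode constitution or enantiomeric purity.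
- Fallback: constitution and configuration are secured separately, setting out from 4.
 - Ethynylmagnesium bromide is added to commercial methyl levulinate (THF, −78 °C) and the alkoxide is trapped in the flask with methyl chloroformate, giving the racemic propargylic carbonate methyl 4-[(methoxycarbonyl)oxy]-4-methylhex-5-ynoate F2.
 - Copper-catalysed propargylic etherification of 4 with F2 (CuCl2 cat., DBU, MeCN, 0 °C), which places the aryloxy group on the tertiary carbon by way of a copper allenylidene, gives the racemic aryl propargyl ether methyl 4-[4-(tert-butyldimethylsilyloxy)-2-formyl-6-methylphenoxy]-4-methylhex-5-ynoate F3.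
 - Semi-hydrogenation (H2, Pd/CaCO3 poisoned with Pb(OAc)2, quinoline, EtOAc) gives the racemate of 12, F4.
 - The enantiomers are separated by preparative chromatography on a chiral stationary phase, returning to the route at 12.

Step 18.
- What may go wrong: syn–anti exchange in the 2-methyl-substituted allylpalladium intermediate, or slow transfer of the hindered alkenyl group from zirconium, could scramble the geometry of the trisubstituted alkene or lead to bond formation at the internal allyl terminus.
- Fallback: the bond is formed at the alkyne oxidation level without an allylpalladium species, setting out from 18 and the free alkynol 22.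
 - Copper-mediated SN2 alkynylation (CuI, copper monoiodide, with NaI, K2CO3, DMF, rt) gives the skipped enynol (6S,10E)-13-[(2S)-6-(tert-butyldimethylsilyloxy)-2,8-dimethyl-2H-chromen-2-yl]-2,6,10-trimethyltrideca-2,10-dien-7-yn-6-ol F5.
 - Hydroxyl-directed trans-hydroalumination of the propargylic alcohol (NaAlH2(OCH2CH2OCH3)2, THF, 0 °C → rt) gives the E-allylic alcohol (6S,7E,10E)-13-[(2S)-6-(tert-butyldimethylsilyloxy)-2,8-dimethyl-2H-chromen-2-yl]-2,6,10-trimethyltrideca-2,7,10-trien-6-ol F6.
 - Desilylation with Bu4NF returns to the route at 26.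

**Further compounds**
F1 | step 9 | methyl (4S)-4-[4-(tert-butyldimethylsilyloxy)-2-ethenyl-6-methylphenoxy]-4-methylhex-5-enoate | COC(=O)CC[C@@](Oc1c(C)cc(O[Si](C)(C)C(C)(C)C)cc1C=C)(C)C=C
F2 | step 8 | methyl 4-[(methoxycarbonyl)oxy]-4-methylhex-5-ynoate (racemic) | COC(=O)CCC(C)(OC(=O)OC)C#C
F3 | step 8 | methyl 4-[4-(tert-butyldimethylsilyloxy)-2-formyl-6-methylphenoxy]-4-methylhex-5-ynoate (racemic) | COC(=O)CCC(C)(Oc1c(C)cc(O[Si](C)(C)C(C)(C)C)cc1C=O)C#C
F4 | step 8 | methyl 4-[4-(tert-butyldimethylsilyloxy)-2-formyl-6-methylphenoxy]-4-methylhex-5-enoate (racemate of 12) | COC(=O)CCC(C)(Oc1c(C)cc(O[Si](C)(C)C(C)(C)C)cc1C=O)C=C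
F5 | step 18 | (6S,10E)-13-[(2S)-6-(tert-butyldimethylsilyloxy)-2,8-dimethyl-2H-chromen-2-yl]-2,6,10-trimethyltrideca-2,10-dien-7-yn-6-ol | CC(C)=CCC[C@](C)(O)C#CC/C(C)=C/CC[C@@]1(C)C=Cc2cc(O[Si](C)(C)C(C)(C)C)cc(C)c2O1
F6 | step 18 | (6S,7E,10E)-13-[(2S)-6-(tert-butyldimethylsilyloxy)-2,8-dimethyl-2H-chromen-2-yl]-2,6,10-trimethyltrideca-2,7,10-trien-6-ol | CC(C)=CCC[C@](C)(O)/C=C/C/C(C)=C/CC[C@@]1(C)C=Cc2cc(O[Si](C)(C)C(C)(C)C)cc(C)c2O1
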